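**Plan**

- Locants used for every compound: C1 ketone carbon, C2 oxirane carbon bearing farnesyl (C1′ onward), C3 oxirane CH, C4 carbinol carbon, C5 ring carbon carrying C7 (CH2OAc), C6 alkene CH.
- Retrosynthetic cuts, in order: the acetate C–O at C7; the oxirane C2–O bond (C3 oxygen as nucleophile, C2 as electrophile); the C2–C1′ bond to farnesyl; the C5–C7 bond; the C1 oxygen, back to an alkene of a cyclohexadiene cis-diol.
- Forward: the six-membered carbocycle is bought as the bromobenzene cis-dihydrodiol. It is hydrated and oxidised to a β-bromo enone, C7 is coupled on, a silylene ring ties C4–O to C7–O, farnesyl is alkylated onto C2, and the oxirane is the last ring to close.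
- Enabling feature: C2 is α to the C1 ketone, so its enolate can take up bromine. The neighbouring C3 oxygen is cis to the C4 oxygen on the six-membered ring, which is the cis-diol of the arene dihydrodiol, so a free C3 oxide is placed to close onto C2.
- Stereochemistry: C3 and C4 come from the chiral pool. C2 is fixed by the closure, because the C3 oxide can displace a C2 bromide only from its own face; this puts the oxirane oxygen cis to C4–O and farnesyl trans. The E alkenes come with farnesyl bromide.

Key step: step 9

Remark: descriptors in the names refer to the locants defined above; commercial trans,trans-farnesyl bromide is taken as the (2E,6E) isomer.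

**Route**

Step 1
Reactants: 1 (1S,2S)-3-bromocyclohexa-3,5-diene-1,2-diol
Product: 2 (3S,4S)-5-bromo-3,4-O-isopropylidene diene (acetonide of 1; alkenes C1=C2 and C5=C6)
Conditions: Me2C(OMe)2, p-TsOH·H2O (cat.), acetone, 0 °C to rt
Reagents that add atoms: 2,2-dimethoxypropane, COC(C)(C)OC
Why: Acid-catalysed transketalisation (acetonide formation) of the cis-1,2-diol touches no stereocentre and gives the ring a shielded face for the next step.

Step 2
Reactants: 2 diene acetonide
Product: 3 (1S,2R,3R,4S)-2,5-dibromo-1-hydroxy-3,4-O-isopropylidene cyclohex-5-ene (bromohydrin; C1–OH cis and C2–Br trans to the acetonide oxygens)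
Conditions: NBS, THF/H2O, 0 °C
Reagents that add atoms: N-bromosuccinimide, O=C1CCC(=O)N1Br; water, O
Why: Bromohydrin formation on the more electron-rich distal alkene: the bromonium ion forms on the face opposite the acetonide and water opens it at the allylic carbon C1 with inversion, which sets C1–OH cis and C2–Br trans to the acetonide oxygens.

Step 3
Reactants: 3 bromohydrin
Product: 4 (1R,3S,4S)-5-bromo-1-hydroxy-3,4-O-isopropylidene cyclohex-5-ene (C2 now CH2)
Conditions: Bu3SnH (1.1 equiv), AIBN (cat.), PhMe, 80 °C
Reagents that add atoms: none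
Why: Radical chain hydrodebromination, in which the stannyl radical should abstract bromine from the secondary sp3 carbon faster than from the vinylic C5–Br bond, and the β-oxygenated C2 radical is reduced without elimination.

Step 4
Reactants: 4 allylic alcohol
Product: 5 (3S,4S)-5-bromo-3,4-O-isopropylidene cyclohex-5-en-1-one (β-bromo enone)
Conditions: Dess–Martin periodinane, CH2Cl2, 0 °C to rt
Reagents that add atoms: none
Why: Dess–Martin oxidation of a secondary allylic alcohol under non-basic conditions spares the acetonide and avoids β-elimination of the C3 oxygen from the new ketone; the C1 carbinol centre is removed on purpose.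

Step 5
Reactants: 5 β-bromo enone; 6 (tributylstannyl)methanol
Product: 7 (3S,4R)-5-(hydroxymethyl)-3,4-O-isopropylidene cyclohex-5-en-1-one
Conditions: Pd(PPh3)4 (cat.), 1,4-dioxane, 90 °C
Reagents that add atoms: (tributylstannyl)methanol (6), OC[Sn](CCCC)(CCCC)CCCC
Why: Migita–Kosugi–Stille coupling: the β-bromo enone adds readily to zerovalent palladium and the α-oxygenated CH2OH group of the stannane transfers in preference to butyl, forming the C5–C7 bond under neutral conditions that the base-sensitive β-alkoxy ketone tolerates.

Step 6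
Reactants: 7 hydroxymethyl enone acetonide
Product: 8 (3S,4R)-3,4-dihydroxy-5-(hydroxymethyl)cyclohex-5-en-1-one (triol enone)
Conditions: CF3CO2H, H2O, THF, 0 °C to rt
Reagents that add atoms: none
Why: Acid-catalysed acetal hydrolysis in dilute aqueous acid at low temperature should free the cis-diol without dehydrating the β-hydroxy ketone.

Step 7
Reactants: 8 triol enone
Product: 9 (3S,4R)-3-hydroxy-4,7-O-(di-tert-butylsilylene) enone (C4–O and C7–O bridged by tBu2Si in a six-membered ring; C3–OH free)
Conditions: tBu2Si(OSO2CF3)2 (1.05 equiv), 2,6-lutidine, DMF, −40 to 0 °C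
Reagents that add atoms: di-tert-butylsilyl bis(trifluoromethanesulfonate), CC(C)(C)[Si](OS(=O)(=O)C(F)(F)F)(OS(=O)(=O)C(F)(F)F)C(C)(C)C
Why: Silylene protection of a 1,3-diol: the primary C7 hydroxyl is silylated first and the tethered silyl triflate closes the six-membered ring onto the C4 oxygen, since the C3 oxygen could be reached only through a seven-membered ring.

Step 8
Reactants: 9 hydroxy enone silylene; 10 (2E,6E)-farnesyl bromide
Product: 12 (2S,3S,4R)-2-[(2E,6E)-farnesyl]-3-hydroxy-4,7-O-(di-tert-butylsilylene) enone, via dilithium β-oxido enolate 11 (not isolated)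
Conditions: LiN(iPr)2 (2.2 equiv), THF, −78 to −40 °C; then 10, DMPU, −78 to −20 °C; AcOH
Reagents that add atoms: (2E,6E)-farnesyl bromide (10), BrC/C=C(\C)CC/C=C(\C)CCC=C(C)C
Why: Alkylation of an aldolate dianion (Fráter–Seebach-type): the C3 oxide cannot be eliminated, the cross-conjugated enolate forms at C2, the only sp3 α-carbon, and the allylic bromide should enter anti to the C3 oxide, giving the 2S centre, which step 9 erases again.

Step 9
Reactants: 12 2-farnesyl-3-hydroxy enone silylene
Product: 15 (2R,3R,4R)-2,3-epoxy-2-[(2E,6E)-farnesyl]-4,7-O-(di-tert-butylsilylene) enone, via dilithium β-oxido enolate 13 (not isolated), via lithium 2-bromo-3-oxido ketone 14 (not isolated)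
Conditions: LiN(iPr)2 (2.1 equiv), THF, −78 to −40 °C; NBS (1.0 equiv), THF, −78 °C, then to 0 °C; AcOH
Reagents that add atoms: none
Why: Two equivalents of LiN(iPr)2 remove the hydroxyl proton and then the C2 proton to give the dianion 13, whose C3 oxide cannot leave, so E1cB elimination towards a phenol is shut off; NBS then brominates the enolate carbon and the neighbouring oxide displaces bromide in an intramolecular SN2 reaction at the carbonyl-activated carbon. The closest known chemistry is the ring-closing half of the Darzens condensation (α-halo-β-oxido carbonyl to α,β-epoxy carbonyl), fed by C-halogenation of an aldolate dianion as in the conversion of β-hydroxy ester dianions into glycidic esters with halogen electrophiles. The oxirane closes in the 3-exo-tet mode, the oxide attacking antiperiplanar to the pseudoaxial C2–Br bond. The new C2 stereocentre is controlled by the C3 carbinol centre of the chiral pool: a three-membered ring on a cyclohexene can only be cis-fused, so the oxygen ends on the face of C3–O and C4–O and farnesyl is pushed to the other face, whichever C2 epimer of 12 enters. The step needs bromine to enter C2 anti to the C3 oxide, because only that bromide can close; the solvated pseudoaxial lithium oxide on the lower face and the preference for axial attack anti to it should secure this. It also needs C-bromination of the enolate to outrun attack of NBS on the three farnesyl alkenes, which one equivalent of NBS at −78 °C without water or acid should secure.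

Step 10
Reactants: 15 epoxy enone silylene
Product: 16 (1R,2R,6R)-2-hydroxy-3-(hydroxymethyl)-6-[(2E,6E)-farnesyl]-7-oxabicyclo[4.1.0]hept-3-en-5-one (epoxy enone diol; 2R,3R,4R in the locants above)
Conditions: HF·pyridine, pyridine, THF, 0 °C
Reagents that add atoms: none
Why: Fluoride-induced cleavage of the di-tert-butylsilylene (Si–O to Si–F exchange); pyridine-buffered HF should spare the electron-poor keto-epoxide and the farnesyl alkenes.

Step 11
Reactants: 16 epoxy enone diol
Product: 17 [(1R,2R,6R)-2-hydroxy-5-oxo-6-[(2E,6E)-3,7,11-trimethyldodeca-2,6,10-trienyl]-7-oxabicyclo[4.1.0]hept-3-en-3-yl]methyl acetate (target)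
Conditions: AcCl (1.05 equiv), 2,4,6-collidine, CH2Cl2, −78 °C
Reagents that add atoms: acetyl chloride, CC(=O)Cl
Why: Selective O-acylation of a primary over a hindered secondary alcohol with acetyl chloride and collidine at low temperature; the C4 hydroxyl, flanked by the oxirane and the substituted alkene carbon, should stay free.

**Compound list**

1 | (1S,2S)-3-bromocyclohexa-3,5-diene-1,2-diol | BrC1=CC=C[C@H](O)[C@@H]1O | starting material
2 | (3S,4S)-5-bromo-3,4-O-isopropylidene diene (acetonide of 1) | BrC1=CC=C[C@@H]2OC(C)(C)O[C@H]12 | intermediate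
3 | (1S,2R,3R,4S)-2,5-dibromo-1-hydroxy-3,4-O-isopropylidene cyclohex-5-ene (bromohydrin) | BrC1=C[C@H](O)[C@@H](Br)[C@@H]2OC(C)(C)O[C@H]12 | intermediate
4 | (1R,3S,4S)-5-bromo-1-hydroxy-3,4-O-isopropylidene cyclohex-5-ene | BrC1=C[C@H](O)C[C@@H]2OC(C)(C)O[C@H]12 | intermediate
5 | (3S,4S)-5-bromo-3,4-O-isopropylidene cyclohex-5-en-1-one | BrC1=CC(=O)C[C@@H]2OC(C)(C)O[C@H]12 | intermediate
6 | (tributylstannyl)methanol | OC[Sn](CCCC)(CCCC)CCCC | starting material
7 | (3S,4R)-5-(hydroxymethyl)-3,4-O-isopropylidene cyclohex-5-en-1-one | OCC1=CC(=O)C[C@@H]2OC(C)(C)O[C@H]12 | intermediate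
8 | (3S,4R)-3,4-dihydroxy-5-(hydroxymethyl)cyclohex-5-en-1-one | OCC1=CC(=O)C[C@H](O)[C@@H]1O | intermediate
9 | (3S,4R)-3-hydroxy-4,7-O-(di-tert-butylsilylene) enone | O=C1C=C2CO[Si](C(C)(C)C)(C(C)(C)C)O[C@H]2[C@@H](O)C1 | intermediate
10 | (2E,6E)-farnesyl bromide | BrC/C=C(\C)CC/C=C(\C)CCC=C(C)C | starting material
11 | dilithium β-oxido enolate of 9 | [Li+].[Li+].[O-]C1=C[C@H]([O-])[C@@H]2O[Si](C(C)(C)C)(C(C)(C)C)OCC2=C1 | intermediate
12 | (2S,3S,4R)-2-[(2E,6E)-farnesyl]-3-hydroxy-4,7-O-(di-tert-butylsilylene) enone | O=C1C=C2CO[Si](C(C)(C)C)(C(C)(C)C)O[C@H]2[C@@H](O)[C@@H]1C/C=C(\C)CC/C=C(\C)CCC=C(C)C | intermediate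
13 | dilithium β-oxido enolate of 12 | [Li+].[Li+].[O-]C1=C(C/C=C(\C)CC/C=C(\C)CCC=C(C)C)[C@H]([O-])[C@@H]2O[Si](C(C)(C)C)(C(C)(C)C)OCC2=C1 | intermediate
14 | lithium 2-bromo-3-oxido ketone (bromine trans to the C3 oxide) | [Li+].O=C1C=C2CO[Si](C(C)(C)C)(C(C)(C)C)O[C@H]2[C@@H]([O-])[C@@]1(Br)C/C=C(\C)CC/C=C(\C)CCC=C(C)C | intermediate
15 | (2R,3R,4R)-2,3-epoxy-2-[(2E,6E)-farnesyl]-4,7-O-(di-tert-butylsilylene) enone | O=C1C=C2CO[Si](C(C)(C)C)(C(C)(C)C)O[C@H]2[C@H]3O[C@@]13C/C=C(\C)CC/C=C(\C)CCC=C(C)C | intermediate
16 | (1R,2R,6R)-2-hydroxy-3-(hydroxymethyl)-6-[(2E,6E)-farnesyl]-7-oxabicyclo[4.1.0]hept-3-en-5-one | OCC1=CC(=O)[C@]2(C/C=C(\C)CC/C=C(\C)CCC=C(C)C)O[C@@H]2[C@@H]1O | intermediate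
17 | [(1R,2R,6R)-2-hydroxy-5-oxo-6-[(2E,6E)-3,7,11-trimethyldodeca-2,6,10-trienyl]-7-oxabicyclo[4.1.0]hept-3-en-3-yl]methyl acetate | CC(=O)OCC1=CC(=O)[C@]2(C/C=C(\C)CC/C=C(\C)CCC=C(C)C)O[C@@H]2[C@@H]1O | target

**Step count and risks**

Total: 11 steps. Longest linear sequence: 11 steps, from 1 to 17; compounds 6 and 10 are bought and enter in steps 5 and 8.

Steps most likely to fail:

1. Step 9 (key step). What may go wrong: enolisation at the γ-positions (C4–H or C7–H) instead of C2; retro-aldol opening of the bromo aldolate; bromination of the amine or of the oxide instead of the enolate carbon; or delivery of bromine syn to the C3 oxide, which gives a bromide that cannot close. Fallback, from 12 back to 15: the anionic one-flask sequence is replaced by halogenation of a neutral silyl enol ether with a separate closure. Treating 12 with Me3SiOSO2CF3 and Et3N in CH2Cl2 at 0 °C should give the bis(trimethylsilyl) dienol ether F1, silylated on the C3 oxygen and on the C1 enol oxygen. NBS in THF at −78 °C should convert it into the 2-bromo-3-(trimethylsilyloxy) ketone F2, with bromine anti to the bulky C3 silyl ether. K2CO3 in MeOH at 0 °C then cleaves the trimethylsilyl ether, and the freed oxide closes the oxirane to 15.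

2. Step 8. What may go wrong: deprotonation at a γ-position, slow alkylation of the aggregated dianion, O-alkylation, or loss of the C3 oxygen followed by aromatisation. Fallback, from 9 back to 12: the enolate is replaced by an azaenolate (Corey–Enders hydrazone alkylation). Condensing 9 with Me2NNH2 (cat. AcOH, EtOH) should give the N,N-dimethylhydrazone F3. LiN(iPr)2 (2.2 equiv) in THF deprotonates its hydroxyl and its α′-carbon C2, and farnesyl bromide should alkylate the azaenolate at carbon to give the 2-farnesyl hydrazone F4. Hydrolysis with aqueous Cu(OAc)2 in THF returns the ketone 12.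

3. Step 3. What may go wrong: competing reduction of the vinylic C5–Br bond, which is needed for the Stille coupling, during the radical debromination. Fallback, from 3 back to 5 (it bypasses 4 and step 4): the order of oxidation and reduction is exchanged. Dess–Martin oxidation of 3 in CH2Cl2 should give the 2,5-dibromo enone acetonide F5, with the C2 bromine trans to the acetonide oxygens. Its C2–Br bond is now activated by the carbonyl and should be cleaved by Bu3SnH with Et3B/air initiation in toluene at −78 to 0 °C, a temperature at which the vinylic bromide should not react, to give 5.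

Further compounds
F1 | step 9 | bis(trimethylsilyl) dienol ether of 12 (C1 enol and C3 oxygens silylated) | C[Si](C)(C)OC1=C(C/C=C(\C)CC/C=C(\C)CCC=C(C)C)[C@H](O[Si](C)(C)C)[C@@H]2O[Si](C(C)(C)C)(C(C)(C)C)OCC2=C1
F2 | step 9 | 2-bromo-2-farnesyl-3-(trimethylsilyloxy) ketone silylene (bromine trans to the C3 oxygen) | O=C1C=C2CO[Si](C(C)(C)C)(C(C)(C)C)O[C@H]2[C@@H](O[Si](C)(C)C)[C@@]1(Br)C/C=C(\C)CC/C=C(\C)CCC=C(C)C
F3 | step 8 | N,N-dimethylhydrazone of 9 | CN(C)N=C1C=C2CO[Si](C(C)(C)C)(C(C)(C)C)O[C@H]2[C@@H](O)C1
F4 | step 8 | N,N-dimethylhydrazone of 12 | CN(C)N=C1C=C2CO[Si](C(C)(C)C)(C(C)(C)C)O[C@H]2[C@@H](O)[C@@H]1C/C=C(\C)CC/C=C(\C)CCC=C(C)C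
F5 | step 3 | 2,5-dibromo-3,4-O-isopropylidene cyclohex-5-en-1-one (C2 bromine trans to the acetonide oxygens) | BrC1=CC(=O)[C@@H](Br)[C@@H]2OC(C)(C)O[C@H]12
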